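**Strategy.** Number the tetrahydrofuran O1–C2(ring A = 3,4,5-trimethoxyphenyl)–C3(C6H2OH)–C4(C7H2–ring B)–C5H2. The route disconnects C4–C5 and C2–C3 in one Prins–pinacol step. The feature exploited is the one-carbon oxygenated branch C6 on C3, flanked by O1-bearing C2 and by C4, next to an unsubstituted C5. A formaldehyde acetal supplies C5, a Z-alkene supplies C3=C4, and C2 migrates from C6 to C3. The precursor is a cis-4-[(Z)-alkenyl]-5-aryl-1,3-dioxolane. The step closes the ring and sets C3 and C4, giving the all-cis alcohol after in-flask reduction; C2 is then equilibrated to trans.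

Key step: step 4

Remark on the chemistry: the borane derived from (+)-α-pinene is taken to deliver the allyl unit to the Si face of the aldehyde, as the parent allyl reagent does. The prescribed precursor and product structures were checked and are stereochemically consistent with the target, so none was changed. The cis-dioxolane is kept because it alone lets ring A and the C6 oxygen both sit equatorial in one chair. The acetal is closed under base (dibromomethane, not acidic exchange with dimethoxymethane) so that the benzylic C2–O bond meets no acid before the key step. Reagents that deliver no non-hydrogen atom are not numbered.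

Step 1
Reactants: 1 3,4,5-trimethoxybenzaldehyde; 2 allenylboronic acid pinacol ester
Product: 5 (1R,2S)-1-(3,4,5-trimethoxyphenyl)but-3-ene-1,2-diol, via (E)-gamma-borylallylborane 3 (not isolated), via anti-boryl borinate adduct 4 (not isolated)
Conditions: 2, (−)-Ipc2BH [from (+)-α-pinene], Et2O, −25 → 0 °C; 1 (limiting), −78 °C; then NaOH, H2O2, THF–H2O, −78 → 0 °C
Reagents that add atoms: hydrogen peroxide (OO)
Why: Hydroboration of the allene gives the thermodynamically preferred (E)-γ-borylallylborane 3, which adds to 1 in a Brown allylboration through a closed chair transition state in which the E geometry sets the anti relation of C2 and C6 and the isopinocampheyl groups direct attack to the Si face of the aldehyde (C2 R), and stereoretentive oxidation of the C–B and O–B bonds of 4 then releases the anti diol without any protecting group.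

Step 2
Reactants: 5 (1R,2S)-1-(3,4,5-trimethoxyphenyl)but-3-ene-1,2-diol; 6 dibromomethane
Product: 7 (4S,5R)-4-ethenyl-5-(3,4,5-trimethoxyphenyl)-1,3-dioxolane
Conditions: NaH, DMF, 0 °C → rt
Reagents that add atoms: none
Why: A double Williamson etherification (alkoxide alkylation, then 5-exo-tet closure of the bromomethyl ether) forms the methylene acetal under basic conditions that touch neither stereocenter, whereas acid-catalysed acetal exchange could ionise the benzylic C2–O bond on which the absolute configuration of the route rests.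

Step 3
Reactants: 7 (4S,5R)-4-ethenyl-5-(3,4,5-trimethoxyphenyl)-1,3-dioxolane; 8 4-allyl-1,2-dimethoxybenzene
Product: 9 (4S,5R)-4-[(1Z)-3-(3,4-dimethoxyphenyl)prop-1-en-1-yl]-5-(3,4,5-trimethoxyphenyl)-1,3-dioxolane
Conditions: Ru(NO3)(=CH-C6H4-2-OiPr)(NHC) (5 mol %; NHC = 1-adamantyl-3-(2,6-diisopropylphenyl)imidazolidin-2-ylidene, C,C-chelating through a metalated adamantyl carbon; C35H47N3O4Ru), 8 (4 equiv), THF, 35 °C, static vacuum
Reagents that add atoms: none
Why: In this Z-selective olefin cross-metathesis the cyclometalated ruthenium catalyst forces both substituents of the ruthenacyclobutane to the side away from the N-aryl group, so the terminal alkene of 7 and the allyl group of 8 (in excess, ethene removed) should couple to the Z-alkene under kinetic control, a reaction type known for allylic-substituted terminal olefins and allylbenzenes, with no stereocenter formed or touched.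

Step 4
Reactants: 9 (4S,5R)-4-[(1Z)-3-(3,4-dimethoxyphenyl)prop-1-en-1-yl]-5-(3,4,5-trimethoxyphenyl)-1,3-dioxolane
Product: 11 [(2S,3S,4S)-4-(3,4-dimethoxybenzyl)-2-(3,4,5-trimethoxyphenyl)oxolan-3-yl]methanol, via all-cis aldehyde 10 (not isolated)
Conditions: SnCl4 (2 equiv), CH2Cl2, −78 → −20 °C; then NaBH4, MeOH, −78 → 0 °C
Reagents that add atoms: none
Why: SnCl4 reversibly opens the methylene acetal, and the oxocarbenium ion on O1 (O1=C5H2, with the C6 oxygen bound to tin) is attacked by C4 of the Z-alkene to form C4–C5 while, as positive charge builds at C3, C2 shifts from C6 to C3 (forming C2–C3) under the push of the tin alkoxide, leaving C6 as the formyl carbon of 10, which NaBH4 reduces in the same flask. The closest known reaction type is the Prins cyclization–pinacol rearrangement of 4-alkenyl-1,3-dioxolanes to 3-acyltetrahydrofurans, including ring-contracting cases of secondary carbinols that end in a formyl group. The tetrahydrofuran ring (O1–C2–C3–C4–C5) closes by a 6-endo-trig Prins closure through a chair to an oxan-4-yl cation, followed by a 1,2-shift that contracts the six-membered ring to five. C4 is set by the Z geometry in the chair that holds ring A on C2 and the tin alkoxide on C6 both equatorial (C7 ends axial), and C3 by the suprafacial migration of C2, which keeps its configuration and leaves C6 on the face of ring A and C7, hence all-cis. The step needs C2 and not the axial hydrogen on C6 to migrate, the shift to outrun a 2-oxonia-Cope/aldol detour and ionisation at benzylic C2, and no epimerisation of 10 at C3; these should be secured by the lone-pair-assisted migratory aptitude of the O1-bearing benzylic C2, by the single chair open to the cis-dioxolane (through which the detour would set C4 identically), by the only moderately cation-stabilising 3,4,5-trimethoxyphenyl ring at low temperature, and by the immediate reduction.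

Step 5
Reactants: 11 [(2S,3S,4S)-4-(3,4-dimethoxybenzyl)-2-(3,4,5-trimethoxyphenyl)oxolan-3-yl]methanol
Product: 12 [(2R,3S,4S)-4-(3,4-dimethoxybenzyl)-2-(3,4,5-trimethoxyphenyl)oxolan-3-yl]methanol
Conditions: CF3CO2H (0.5 equiv), CH2Cl2, 0 °C → rt, stopped when the cis isomer is consumed; aq NaHCO3
Reagents that add atoms: none
Why: In this acid-mediated SN1 epimerisation, reversible ionisation of the benzylic C2–O1 bond gives a ring-A-stabilised cation that the tethered O1 should recapture far faster than ring B can attack it, so C2 equilibrates to the less crowded 2,3-trans isomer while C3 and C4, which can neither ionise nor enolise at the alcohol oxidation level, stay fixed.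

**Compound list**

1 | 3,4,5-trimethoxybenzaldehyde | COc1cc(C=O)cc(OC)c1OC | starting material
2 | 4,4,5,5-tetramethyl-2-(propa-1,2-dien-1-yl)-1,3,2-dioxaborolane (allenylboronic acid pinacol ester) | C=C=CB1OC(C)(C)C(C)(C)O1 | starting material
3 | [(2E)-3-(4,4,5,5-tetramethyl-1,3,2-dioxaborolan-2-yl)prop-2-en-1-yl]bis(isopinocampheyl)borane, isopinocampheyl groups from (+)-α-pinene | CC1(C)OB(/C=C/CB([C@@H]2C[C@@H]3C[C@H]([C@H]2C)C3(C)C)[C@@H]2C[C@@H]3C[C@H]([C@H]2C)C3(C)C)OC1(C)C | intermediate
4 | (1S,2S)-2-(4,4,5,5-tetramethyl-1,3,2-dioxaborolan-2-yl)-1-(3,4,5-trimethoxyphenyl)but-3-en-1-yl bis(isopinocampheyl)borinate (anti adduct) | C=C[C@H](B1OC(C)(C)C(C)(C)O1)[C@H](OB([C@@H]2C[C@@H]3C[C@H]([C@H]2C)C3(C)C)[C@@H]2C[C@@H]3C[C@H]([C@H]2C)C3(C)C)c1cc(OC)c(OC)c(OC)c1 | intermediate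
5 | (1R,2S)-1-(3,4,5-trimethoxyphenyl)but-3-ene-1,2-diol (anti diol) | C=C[C@H](O)[C@H](O)c1cc(OC)c(OC)c(OC)c1 | intermediate
6 | dibromomethane | BrCBr | starting material
7 | (4S,5R)-4-ethenyl-5-(3,4,5-trimethoxyphenyl)-1,3-dioxolane (cis) | C=C[C@@H]1OCO[C@@H]1c1cc(OC)c(OC)c(OC)c1 | intermediate
8 | 4-allyl-1,2-dimethoxybenzene | C=CCc1ccc(OC)c(OC)c1 | starting material
9 | (4S,5R)-4-[(1Z)-3-(3,4-dimethoxyphenyl)prop-1-en-1-yl]-5-(3,4,5-trimethoxyphenyl)-1,3-dioxolane (cis-dioxolane, Z-alkene) | COc1ccc(C/C=C\[C@@H]2OCO[C@@H]2c2cc(OC)c(OC)c(OC)c2)cc1OC | intermediate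
10 | (2S,3R,4S)-4-(3,4-dimethoxybenzyl)-2-(3,4,5-trimethoxyphenyl)oxolane-3-carbaldehyde (all-cis) | COc1ccc(C[C@@H]2CO[C@H](c3cc(OC)c(OC)c(OC)c3)[C@@H]2C=O)cc1OC | intermediate
11 | [(2S,3S,4S)-4-(3,4-dimethoxybenzyl)-2-(3,4,5-trimethoxyphenyl)oxolan-3-yl]methanol (all-cis) | COc1ccc(C[C@@H]2CO[C@H](c3cc(OC)c(OC)c(OC)c3)[C@@H]2CO)cc1OC | intermediate
12 | [(2R,3S,4S)-4-(3,4-dimethoxybenzyl)-2-(3,4,5-trimethoxyphenyl)oxolan-3-yl]methanol (2,3-trans, 3,4-cis) | COc1ccc(C[C@@H]2CO[C@@H](c3cc(OC)c(OC)c(OC)c3)[C@@H]2CO)cc1OC | target

Total step count: 5. Longest linear sequence: 5 steps (1 → 5 → 7 → 9 → 11 → 12).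

**Steps most likely to fail**

Step 4. The cationic cascade may be diverted in three ways: a 1,2-hydride shift from C6 in place of carbon migration, a stepwise oxonia-Cope/aldol closure that loses control at C3, or ionisation of the benzylic C2–O bond before cyclisation, which would erode enantiopurity. The fallback forms C3–C4 by radical cyclisation; it sets out from 1 and returns at 12.
- Vinylmagnesium bromide (THF, 0 °C) converts 1 into racemic 1-(3,4,5-trimethoxyphenyl)prop-2-en-1-ol F1.
- Sharpless kinetic resolution (Ti(OiPr)4, L-(+)-diisopropyl tartrate, tBuOOH, 4 Å sieves, CH2Cl2, −20 °C, stopped below half conversion) should epoxidise the (R)-alcohol selectively to the erythro epoxy alcohol (S)-[(2R)-oxiran-2-yl](3,4,5-trimethoxyphenyl)methanol F2.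
- Commercial (E)-3-(3,4-dimethoxyphenyl)prop-2-en-1-ol and PBr3 give (E)-4-(3-bromoprop-1-en-1-yl)-1,2-dimethoxybenzene F3.
- O-Alkylation of F2 with F3 (NaH, Bu4NI, THF, 0 °C) gives the epoxy cinnamyl ether (2R)-2-[(S)-{[(2E)-3-(3,4-dimethoxyphenyl)prop-2-en-1-yl]oxy}(3,4,5-trimethoxyphenyl)methyl]oxirane F4.
- Cp2TiCl (trivalent titanium, made from Cp2TiCl2 and zinc dust, THF, rt) opens the epoxide homolytically to the C3 radical, which closes 5-exo-trig onto the cinnamyl alkene. Reduction of the benzylic C7 radical and acidic work-up should give 12 directly, since this cyclisation mode is known to favour the 2,3-trans-3,4-cis arrangement in this lignan class.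

Step 3. Z control or conversion may be lost through catalyst deactivation by the allylic acetal oxygens, through homodimerisation of 8, or through migration of the allyl double bond into conjugation. The fallback builds the alkene by olefination; it sets out from 7 and returns at 9.
- Lemieux–Johnson cleavage of 7 (OsO4 cat., NaIO4, 2,6-lutidine, dioxane–H2O) gives (4R,5R)-5-(3,4,5-trimethoxyphenyl)-1,3-dioxolane-4-carbaldehyde F5.
- Commercial 4-(2-bromoethyl)-1,2-dimethoxybenzene and PPh3 (toluene, reflux) give [2-(3,4-dimethoxyphenyl)ethyl]triphenylphosphonium bromide F6.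
- NaHMDS (THF, −78 °C, lithium-free) converts F6 into [2-(3,4-dimethoxyphenyl)ethylidene]triphenylphosphorane F7.
- Adding F5 to F7 at −78 °C should give 9 by the Z-selective Wittig reaction of a non-stabilised ylide. The low temperature limits epimerisation of F5 next to the formyl group.

Step 5. Friedel–Crafts capture of the C2 cation by ring B (aryltetralin formation) or elimination toward C3 may compete with reclosure by O1, or equilibration may stay incomplete. The fallback inverts C2 through a radical, which cannot alkylate ring B; it sets out from 11 and returns at 12 and makes no new compound. It is a thiol-catalysed radical-chain epimerisation (tri-tert-butoxysilanethiol cat., di-tert-butyl hyponitrite as initiator, benzene, 60 °C). Reversible hydrogen-atom abstraction by the thiyl radical at the weakest C–H bond, the benzylic α-oxy C2–H, should equilibrate C2 alone to the 2,3-trans isomer.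

**Further compounds**

F1 | step 4 | racemic 1-(3,4,5-trimethoxyphenyl)prop-2-en-1-ol | C=CC(O)c1cc(OC)c(OC)c(OC)c1
F2 | step 4 | (S)-[(2R)-oxiran-2-yl](3,4,5-trimethoxyphenyl)methanol | COc1cc(cc(OC)c1OC)[C@H](O)[C@H]1CO1
F3 | step 4 | (E)-4-(3-bromoprop-1-en-1-yl)-1,2-dimethoxybenzene | COc1ccc(/C=C/CBr)cc1OC
F4 | step 4 | (2R)-2-[(S)-{[(2E)-3-(3,4-dimethoxyphenyl)prop-2-en-1-yl]oxy}(3,4,5-trimethoxyphenyl)methyl]oxirane | COc1cc(cc(OC)c1OC)[C@H](OC/C=C/c1ccc(OC)c(OC)c1)[C@H]1CO1
F5 | step 3 | (4R,5R)-5-(3,4,5-trimethoxyphenyl)-1,3-dioxolane-4-carbaldehyde | O=C[C@@H]1OCO[C@@H]1c1cc(OC)c(OC)c(OC)c1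
F6 | step 3 | [2-(3,4-dimethoxyphenyl)ethyl]triphenylphosphonium bromide | COc1ccc(CC[P+](c2ccccc2)(c2ccccc2)c2ccccc2)cc1OC.[Br-]
F7 | step 3 | [2-(3,4-dimethoxyphenyl)ethylidene]triphenylphosphorane | COc1ccc(CC=P(c2ccccc2)(c2ccccc2)c2ccccc2)cc1OC
F0 | step 5 | none | none
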